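**Retrosynthetic overview**
1. Target 19 ⇐ epoxide 18 ⇐ alkene 17: C5–H and C6–OH come last, by α-face epoxidation of the C5=C6 alkene and radical (anti-Markovnikov) epoxide opening.
2. 17 ⇐ allylic alcohol 14 + methyl acrylate 15: the C7–C11 bond is made by allylic C-alkylation with net retention.
3. 14 ⇐ enone 12: C8 acetate by α′-acetoxylation, then reduction of both ketones (C1, C7).
4. 12 ⇐ (R)-Wieland–Miescher ketone 7: C4 carbinol by γ-methylenation and Markovnikov hydration.
5. 7 ⇐ (R)-Hajos–Parrish ketone 5 ⇐ 1 + 2: ring B is formed first (proline-catalysed annulation onto the cyclopentanedione); ring A is formed second, by one-carbon ring expansion of the cyclopentanone.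

Assumption: positions are numbered as in eudesmane (ring A = C1–C5, C10; ring B = C5–C10; C14 on C10; C15 on C4; C11–C13 on C7), β is the face of the C14 methyl, and Δ5 means C5=C6.

**Step 1**
Reactants: 1 2-methylcyclopentane-1,3-dione; 2 but-3-en-2-one
Product: 3 2-methyl-2-(3-oxobutyl)cyclopentane-1,3-dione
Conditions: H2O, rt
Reagents that add atoms: none
Why: Michael addition of the acidic 1,3-dione to the enone needs no added base and stops at the achiral triketone.

**Step 2**
Reactants: 3 2-methyl-2-(3-oxobutyl)cyclopentane-1,3-dione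
Product: 5 (7aR)-7a-methyl-2,3,7,7a-tetrahydro-1H-indene-1,5(6H)-dione, via ketol 4 (not isolated)
Conditions: (R)-proline (3 mol %), DMF, rt; then H2SO4 (cat.), 95 °C
Reagents that add atoms: none
Why: Hajos–Parrish–Eder–Sauer–Wiechert reaction; the enamine-mediated desymmetrising aldol closes ring B and sets the quaternary C10 as R (mirror image of the (S)-proline series), and acid dehydration gives the enone.

**Step 3**
Reactants: 5 (7aR)-7a-methyl-2,3,7,7a-tetrahydro-1H-indene-1,5(6H)-dione
Product: 7 (8aR)-8a-methyl-3,4,8,8a-tetrahydronaphthalene-1,6(2H,7H)-dione, via α-silyl ketone 6 (not isolated)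
Conditions: Me3SiCHN2 (1.2 equiv), BF3·OEt2 (1.2 equiv), CH2Cl2, −78 to −30 °C; then 1 M HCl, THF, rt
Reagents that add atoms: (trimethylsilyl)diazomethane C[Si](C)(C)C=[N+]=[N-]
Why: Lewis-acid-promoted diazoalkane homologation (Tiffeneau–Demjanov-type 1,2-shift); the strained saturated cyclopentanone reacts in preference to the conjugated ketone, the less substituted CH2 migrates so the carbonyl stays next to the quaternary carbon, the hindered α-silyl cyclohexanone resists a second insertion, and protodesilylation gives six-membered ring A without touching C10.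

**Step 4**
Reactants: 7 (8aR)-8a-methyl-3,4,8,8a-tetrahydronaphthalene-1,6(2H,7H)-dione
Product: 10 (8aR)-8a-methyl-4-methylidene-3,4,8,8a-tetrahydronaphthalene-1,6(2H,7H)-dione, via dienol ether 8 (not isolated), via ethoxymethyl enone 9 (not isolated)
Conditions: CH2(OEt)2, POCl3, NaOAc, CHCl3, reflux
Reagents that add atoms: diethoxymethane CCOCOCC
Why: Annen-type γ-methylenation of an enone, as used for 6-methylene steroids; the transient dienol ether is alkoxymethylated at the γ-carbon C4 and loses ethanol to give the linear dienone, while the saturated C1 ketone is left alone.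

**Step 5**
Reactants: 10 (8aR)-8a-methyl-4-methylidene-3,4,8,8a-tetrahydronaphthalene-1,6(2H,7H)-dione
Product: 12 4α-hydroxy-4β,10β-dimethyl-Δ5-octalin-1,7-dione, via hydroperoxide 11 (not isolated)
Conditions: tris(dipivaloylmethanato)manganese (Mn(dpm)3, 10 mol %), PhSiH3, O2 (1 atm), i-PrOH/CH2Cl2, 0 °C; then PPh3
Reagents that add atoms: dioxygen O=O
Why: Mukaiyama hydration by hydrogen-atom transfer, run in the vinylogous sense; H adds to terminal C15, the dienyl radical is trapped by O2 at the tertiary γ-carbon C4 (keeping the enone conjugated) from the α-face away from the pseudo-axial C14 methyl, which sets 4α-OH/4β-CH3.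

**Step 6**
Reactants: 12 4α-hydroxy-4β,10β-dimethyl-Δ5-octalin-1,7-dione
Product: 13 8α-acetoxy-4α-hydroxy-4β,10β-dimethyl-Δ5-octalin-1,7-dione
Conditions: Mn(OAc)3·2H2O (3 equiv), benzene, reflux (Dean–Stark)
Reagents that add atoms: manganese triacetate CC(=O)[O-].CC(=O)[O-].CC(=O)[O-].[Mn+3]
Why: α′-acetoxylation of an enone with manganese triacetate through the manganese enolate at C8, the only α′ position; the acetate is delivered anti to the C14 methyl and this epimerisable centre settles equatorial (8α), while the saturated ketone and tertiary alcohol react far more slowly.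

**Step 7**
Reactants: 13 8α-acetoxy-4α-hydroxy-4β,10β-dimethyl-Δ5-octalin-1,7-dione
Product: 14 8α-acetoxy-4β,10β-dimethyl-Δ5-octalin-1β,4α,7β-triol
Conditions: NaBH4, CeCl3·7H2O, MeOH, −40 °C
Reagents that add atoms: none
Why: Luche reduction; axial hydride attack from the α-face on both ketones gives the equatorial 1β-OH (as in the known borohydride reduction of the Wieland–Miescher ketone) and the pseudo-equatorial allylic 7β-OH trans to the 8α-acetate, and the cold, weakly acidic medium suppresses acetyl migration.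

**Step 8**
Reactants: 14 8α-acetoxy-4β,10β-dimethyl-Δ5-octalin-1β,4α,7β-triol; 15 methyl acrylate
Product: 17 methyl 8α-acetoxy-1β,4α-dihydroxy-7αH-eudesma-5,11(13)-dien-12-oate, via allylic hydrogen carbonate 16 (not isolated)
Conditions: Pd(PPh3)4 (5 mol %), PBu3 (50 mol %), CO2 (1 atm), methyl acrylate (5 equiv), t-BuOH/THF, 60 °C
Reagents that add atoms: none
Why: Proposed new method: a dehydrative allylic Morita–Baylis–Hillman alkylation under dual zerovalent-palladium/nucleophilic-phosphine catalysis, in which CO2 turns the allylic 7β-OH into hydrogen carbonate 16, Pd(PPh3)4 ionises it with inversion onto the open α-face (the β-face of the C5–C7 allyl unit is shielded by the C14 and C15 methyls and no syn β-hydrogen is available), PBu3 adds to methyl acrylate to give a soft phosphonium enolate that attacks C7 (C5 is fully substituted) anti to palladium, and hydrogencarbonate-assisted loss of PBu3 restores the acrylate, so the C7–C11 bond forms with net retention (7β) and water is the only by-product; the closest known reaction types are the intramolecular phosphine/palladium co-catalysed enone cycloallylation and the Tsuji–Trost alkylation of free allylic alcohols activated by CO2 or Et3B.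

**Step 9**
Reactants: 17 methyl 8α-acetoxy-1β,4α-dihydroxy-7αH-eudesma-5,11(13)-dien-12-oate
Product: 18 methyl 8α-acetoxy-5α,6α-epoxy-1β,4α-dihydroxy-7αH-eudesm-11(13)-en-12-oate
Conditions: mCPBA, CH2Cl2, 0 °C
Reagents that add atoms: mCPBA OOC(=O)c1cccc(Cl)c1
Why: Hydroxyl-directed (Henbest) Prilezhaev epoxidation; only the electron-rich trisubstituted C5=C6 alkene reacts (the acrylate is inert), and the allylic 4α-OH together with β-face shielding by C14, C15 and the 7β side chain gives the 5α,6α-epoxide.

**Step 10**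
Reactants: 18 methyl 8α-acetoxy-5α,6α-epoxy-1β,4α-dihydroxy-7αH-eudesm-11(13)-en-12-oate
Product: 19 methyl 8α-acetoxy-1β,4α,6α-trihydroxy-5αH,7αH-eudesm-11(13)-en-12-oate
Conditions: bis(cyclopentadienyl)titanium dichloride (Cp2TiCl2, 20 mol %), Mn powder, 2,4,6-collidine hydrochloride, cyclohexa-1,4-diene, THF, rt
Reagents that add atoms: none
Why: Nugent–RajanBabu/Gansäuer reductive epoxide opening with trivalent titanium; homolysis gives the tertiary C5 radical and leaves oxygen on C6 (6α-OH), and hydrogen-atom transfer from cyclohexadiene to C5 from the α-face (the β-face is flanked by the C14 and C15 methyls) gives the trans-decalin 5α-H, the acrylate being out of reach for any favourable radical ring closure.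

**Compound list**
1 | 2-methylcyclopentane-1,3-dione | CC1C(=O)CCC1=O | starting material
2 | but-3-en-2-one (methyl vinyl ketone) | CC(=O)C=C | starting material
3 | 2-methyl-2-(3-oxobutyl)cyclopentane-1,3-dione | CC(=O)CCC1(C)C(=O)CCC1=O | intermediate
4 | (3aR,7aR)-3a-hydroxy-7a-methylhexahydro-1H-indene-1,5(4H)-dione (cis-fused ketol) | C[C@@]12CCC(=O)C[C@]1(O)CCC2=O | intermediate
5 | (7aR)-7a-methyl-2,3,7,7a-tetrahydro-1H-indene-1,5(6H)-dione ((R)-Hajos–Parrish ketone) | C[C@@]12CCC(=O)C=C1CCC2=O | intermediate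
6 | (8aR)-8a-methyl-2-(trimethylsilyl)-3,4,8,8a-tetrahydronaphthalene-1,6(2H,7H)-dione (C2 epimers) | C[C@@]12CCC(=O)C=C1CCC([Si](C)(C)C)C2=O | intermediate
7 | (8aR)-8a-methyl-3,4,8,8a-tetrahydronaphthalene-1,6(2H,7H)-dione ((R)-Wieland–Miescher ketone) | C[C@@]12CCC(=O)C=C1CCCC2=O | intermediate
8 | (8aR)-6-ethoxy-8a-methyl-3,7,8,8a-tetrahydronaphthalen-1(2H)-one (dienol ether) | C[C@@]12CCC(OCC)=CC1=CCCC2=O | intermediate
9 | (8aR)-4-(ethoxymethyl)-8a-methyl-3,4,8,8a-tetrahydronaphthalene-1,6(2H,7H)-dione (C4 epimers) | C[C@@]12CCC(=O)C=C1C(COCC)CCC2=O | intermediate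
10 | (8aR)-8a-methyl-4-methylidene-3,4,8,8a-tetrahydronaphthalene-1,6(2H,7H)-dione | C[C@@]12CCC(=O)C=C1C(=C)CCC2=O | intermediate
11 | 4α-hydroperoxy-4β,10β-dimethyl-Δ5-octalin-1,7-dione | C[C@@]12CCC(=O)C=C1[C@](C)(OO)CCC2=O | intermediate
12 | 4α-hydroxy-4β,10β-dimethyl-Δ5-octalin-1,7-dione ((4R,8aR)-4-hydroxy-4,8a-dimethyl-3,4,8,8a-tetrahydronaphthalene-1,6(2H,7H)-dione) | C[C@@]12CCC(=O)C=C1[C@](C)(O)CCC2=O | intermediate
13 | 8α-acetoxy-4α-hydroxy-4β,10β-dimethyl-Δ5-octalin-1,7-dione | C[C@@]12C[C@H](OC(C)=O)C(=O)C=C1[C@](C)(O)CCC2=O | intermediate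
14 | 8α-acetoxy-4β,10β-dimethyl-Δ5-octalin-1β,4α,7β-triol | C[C@@]12C[C@H](OC(C)=O)[C@@H](O)C=C1[C@](C)(O)CC[C@H]2O | intermediate
15 | methyl acrylate | C=CC(=O)OC | starting material
16 | 7β-O-hydrogen carbonate of 14 | C[C@@]12C[C@H](OC(C)=O)[C@@H](OC(=O)O)C=C1[C@](C)(O)CC[C@H]2O | intermediate
17 | methyl 8α-acetoxy-1β,4α-dihydroxy-7αH-eudesma-5,11(13)-dien-12-oate | C[C@@]12C[C@H](OC(C)=O)[C@@H](C(=C)C(=O)OC)C=C1[C@](C)(O)CC[C@H]2O | intermediate
18 | methyl 8α-acetoxy-5α,6α-epoxy-1β,4α-dihydroxy-7αH-eudesm-11(13)-en-12-oate | C[C@@]12C[C@H](OC(C)=O)[C@@H](C(=C)C(=O)OC)[C@@H]3O[C@]13[C@](C)(O)CC[C@H]2O | intermediate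
19 | methyl 8α-acetoxy-1β,4α,6α-trihydroxy-5αH,7αH-eudesm-11(13)-en-12-oate | C=C(C(=O)OC)[C@H]1[C@H](O)[C@@H]2[C@@](C)(C[C@@H]1OC(C)=O)[C@H](O)CC[C@@]2(C)O | target

**Total step count:** 10. **Longest linear sequence:** 10 steps (1 → 19; 2 and 15 are commercial).

**Steps most likely to fail**

Step 8 (the proposed new step) may fail through phosphine-promoted acetyl migration from O8 to O7, ionisation at the tertiary allylic C4–OH, or slow release of the phosphine. The fallback sets out from 14 and comes back at 17, using known chemistry. Tsuji–Trost alkylation of the free allylic alcohol with methyl acetoacetate under Pd(PPh3)4/Et3B (THF, 50 °C; soft nucleophile, net retention) gives methyl 2-(8α-acetoxy-1β,4α-dihydroxy-4β,10β-dimethyl-Δ5-octalin-7β-yl)-3-oxobutanoate F3. Aqueous formaldehyde with K2CO3 in THF then effects deacetylative methylenation (aldol, acetyl transfer, loss of acetate) to give 17.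

Step 5 may give oxygenation at C6 instead of C4, simple reduction of the dienone, or a poor α/β ratio. The fallback sets out from 10 and comes back at 12 by an ionic route. Dimethyldioxirane in acetone at 0 °C epoxidises the more electron-rich C4=C15 alkene from the α-face to give the 4α,15-epoxy-10β-methyl-Δ5-octalin-1,7-dione F1. LiI/AcOH in THF opens it at the primary carbon to the 4α-hydroxy-15-iodo-4β,10β-dimethyl-Δ5-octalin-1,7-dione F2. Bu3SnH with Et3B/air at 0 °C removes the iodine to give 12.

Step 10 may suffer from radical addition to the acrylate, lactonisation of the titanium alkoxide onto the ester, or Lewis-acid semipinacol opening of the tertiary epoxy alcohol. The fallback sets out from 17 and comes back at 19 without the epoxide. Conjugate addition of benzeneselenol (PhSeH, cat. Et3N, CH2Cl2) masks the acrylate as methyl 8α-acetoxy-1β,4α-dihydroxy-13-(phenylselanyl)-7αH-eudesm-5-en-12-oate F4. BH3·THF hydroborates the C5=C6 alkene from the α-face (boron on C6, hydrogen on C5). H2O2/aq. NaHCO3 then oxidises the C–B bond to 6α-OH and selenium to the selenoxide, methyl 8α-acetoxy-1β,4α,6α-trihydroxy-13-(phenylseleninyl)-5αH,7αH-eudesman-12-oate F5, which undergoes syn-elimination at rt to restore the 11(13)-alkene and give 19.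

**Further compounds**
F1 | step 5 | 4α,15-epoxy-10β-methyl-Δ5-octalin-1,7-dione (spiro-epoxide of 10) | C[C@@]12CCC(=O)C=C1[C@@]3(CO3)CCC2=O
F2 | step 5 | 4α-hydroxy-15-iodo-4β,10β-dimethyl-Δ5-octalin-1,7-dione | C[C@@]12CCC(=O)C=C1[C@](CI)(O)CCC2=O
F3 | step 8 | methyl 2-(8α-acetoxy-1β,4α-dihydroxy-4β,10β-dimethyl-Δ5-octalin-7β-yl)-3-oxobutanoate | C[C@@]12C[C@H](OC(C)=O)[C@@H](C(C(C)=O)C(=O)OC)C=C1[C@](C)(O)CC[C@H]2O
F4 | step 10 | methyl 8α-acetoxy-1β,4α-dihydroxy-13-(phenylselanyl)-7αH-eudesm-5-en-12-oate | C[C@@]12C[C@H](OC(C)=O)[C@@H](C(C[Se]c3ccccc3)C(=O)OC)C=C1[C@](C)(O)CC[C@H]2O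
F5 | step 10 | methyl 8α-acetoxy-1β,4α,6α-trihydroxy-13-(phenylseleninyl)-5αH,7αH-eudesman-12-oate | O=[Se](CC(C(=O)OC)[C@H]1[C@H](O)[C@@H]2[C@@](C)(C[C@@H]1OC(C)=O)[C@H](O)CC[C@@]2(C)O)c3ccccc3
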